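The rate constants stand for no real mixture; the rest is arithmetic.

I follow the reagent.

solid substrate 29 mM; reagent 43.5 mM; second substrate 14.5 mM (in portions, 3); catalyst 3.5 mM; time 1.5 h; the portions of second substrate follow each other after 1.0 min, the first at the start

    second substrate + reagent + catalyst → catalyst + second product (k1 = 3900 M⁻² min⁻¹)
    starting material + reagent → uncatalysed product (k2 = 0.90 M⁻¹ min⁻¹)
    solid substrate ⇌ starting material, rate k3*(cs3 - [starting material]) while solid is left; crystals form when [starting material] > cs3 (cs3 = 2.4 mM, k3 = 2.6 min⁻¹)
    starting material + reagent + catalyst → catalyst + target (k4 = 660 M⁻² min⁻¹)
    second substrate ⇌ dormant form (K5 = 0.76, k5 = 0.12 min⁻¹)

- solid, in amounts per volume of the solution: solid substrate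
- at the start none of the solid substrate is in solution
- what has only dissolved of solid substrate counts as not reacted
- the reaction counts as stopped when no species that holds the solid substrate changes by six tenths of a point or more over the second half of the time
- run time (flask): 1.5 h

* the state of affairs at 1.5 h: stopped, and by what, or still going (for what has run out or reacted, a solid counts together with what of it has only dissolved) (forward and back rates have come level / all of the solid substrate has reacted / no working catalyst is left / the reagent has run out first / it is still moving)
* how much target there is at 1.5 h, in percent of the solid substrate charged
* how much uncatalysed product there is at 1.5 h, in percent of the solid substrate charged

I begin with the catalysed step and nothing else running. The solid refills the solution with a half-time of 0.267 min, far shorter than the half-life of starting material by the catalysed step alone at the charged amounts, 0.11 h. So I hold starting material at its solubility, 8.28% of the solid charge. The reagent then decays pseudo-first-order with a half-life of 2.08 h, and in 1.5 h the reaction consumes reagent equal to 58.9% of the solid charge, as target.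

Next I add the uncatalysed step. It draws on the same reagent and the same dissolved starting material, so its rate constant adds to the catalysed constant times the catalyst. I carry the half-life that this sum gives as the saturated half-life, 1.50 h: the time in which both routes together, fed by solution at solubility, halve the reagent. The reacted share rises to 75.0% of the solid charge, and target takes 72.0% of it, which gives 54.0% target.

Last comes the second substrate. Its half-lives, 1.2 min by the catalysed step and 0.096 h by the forward step alone towards the dormant form, are far shorter than the saturated half-life. So I take its charge off the reagent at the start. This is the crossing in my reckoning: I book the reagent to the second substrate for the first minutes and to the saturated half-life afterwards. The second substrate costs a third of the reagent and leaves spare reagent equal to 100% of the solid charge. Of that, 50.0% of the solid charge reacts by 1.5 h, which is 36.0% target and 14.0% uncatalysed product. Spare reagent equal to 50.0% of the solid charge remains, with solid beside it, so I call this flask still going.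

The forecast reads: it is still moving, with 35.9% target and 14% uncatalysed product, since “the remaining reagent decays slowly and only about half the solid has reacted”.

The simulation of this flask reads: it is still moving, with 35.9% target and 14.0% uncatalysed product at 1.5 h. Reagent stands at 33.4% of its own charge at that time. In the neighbour flask with 25 mM of second substrate, spare reagent is 63.8% of the solid charge. The same saturated half-life then gives 31.9% of the solid charge reacted, or 23.0% target and 8.93% uncatalysed product. That neighbour holds 24.0% target and 9.34% uncatalysed product.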